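Early times showed a rise of target in the teal run, while its starting material still stood at 89.9 % after 12.0 h, so I reckoned in slopes.

| setting | red | teal | amber | south-west | north-west | east |
|---|---|---|---|---|---|---|
| starting material | 10 mM | 10 mM | 15 mM | 10 mM | 10 mM | 10 mM |
| second substrate | 0.25 equiv | 0.38 equiv | 0.50 equiv | 0.500 equiv | 0.500 equiv | 0.500 equiv |
| free catalyst | 2.2 mol% | 2.2 mol% | 2.2 mol% | 2.2 mol% | 2.2 mol% | 2.2 mol% |
| temperature | 2 °C | 19 °C | 2 °C | 25 °C | −5 °C | 10 °C |
| remark | run made earlier | run made earlier | run made earlier |  |  |  |
| time |  |  |  | 20 h | 20 h | 20 h |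

- red (time / h: target / %, starting material / %): 3.00: 0.5, 96.8; 10.0: 3.0, 96.3; 20.0: 2.4, 97.1; 25.0: 1.8, 94.7; 40.0: 2.2, 95.2
- teal (time / h: target / %, starting material / %): 1.00: 1.3, 98.5; 2.00: 0.9, 96.4; 3.00: 1.9, 96.5; 6.00: 5.7, 94.8; 12.0: 9.0, 89.9
- amber (time / h: target / %, starting material / %): 3.00: 0, 97.7; 6.00: 0, 97.8; 10.0: 0, 97.3; 20.0: 2.7, 94.7; 40.0: 2.0, 94.4

(readings scatter by 1 percentage point)

- what is said of target includes crystals
- crystals is a solid; its amount is given per volume of the solution
- on the list of suspects stand: catalyst intermediate B -> free catalyst + second product; catalyst intermediate A <-> free catalyst + target; second substrate + free catalyst <-> catalyst intermediate B; starting material + free catalyst <-> catalyst intermediate A; crystals <-> target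

1. which flask leads in amount of target, in percent of the starting material charged ("all alike" within 1.5 percentage points) (south-west / north-west / east / all alike)
2. how much target is there at the end, in percent of the starting material charged: south-west
3. how much target is there at the end, in percent of the starting material charged: north-west
4. how much target is there at the end, in percent of the starting material charged: east

My measure was the turnover frequency: target made per hour, as a share of the starting material charged, divided by the catalyst loading. Red and amber share a temperature, so I pooled their readings, summed target over summed time. Teal I summed likewise. I then worked in decades, and took the temperature dependence from the gap between the two.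

turnover frequency at 2 °C: 0.0375 h⁻¹

turnover frequency at 19 °C: 0.356 h⁻¹

gap between the two: 0.977 of a decade

apparent activation energy: 88.5 kJ mol⁻¹

I used this apparent activation energy of the turnover frequency to carry the slope to each flask.

turnover frequency at 25 °C: 0.741 h⁻¹

target after 20 h: south-west 32.6 %, north-west 0.601 %, east 4.92 %

The weak link was the cold slope, since red and amber read flat from 20.0 h to 40.0 h. My line puts them at 3.30 % at the end, and they read 2.2 % and 2.0 %, each about one standard deviation off, so the scatter could not choose between a line and a plateau. I reforged the link on those two last readings, which gave 37.8 % for south-west. I kept 32.6 % as my number.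

The forecast, reading a slow start “with target plateauing at equilibrium”, gave south-west 15 %, north-west 0.5 % and east 4.8 %, with south-west leading.

The flasks gave south-west 27.5 %, north-west 0.524 % and east 4.21 %, so south-west led.

    catalyst intermediate B → free catalyst + second product (k = 1.10 h⁻¹, Ea = 84.0 kJ mol⁻¹)
    catalyst intermediate A ⇌ free catalyst + target (K = 0.00340 M, k = 0.720 h⁻¹, Ea = 88.0 kJ mol⁻¹, ΔH = −33.0 kJ mol⁻¹)
    second substrate + free catalyst ⇌ catalyst intermediate B (K = 5200 M⁻¹, k = 520 M⁻¹ h⁻¹, Ea = 39.0 kJ mol⁻¹, ΔH = −6.00 kJ mol⁻¹)
    starting material + free catalyst ⇌ catalyst intermediate A (K = 3700 M⁻¹, k = 8300 M⁻¹ h⁻¹, Ea = 53.0 kJ mol⁻¹, ΔH = −9.00 kJ mol⁻¹)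
    crystals ⇌ target, rate k5*(cs5 - [target]) while solid is left; crystals form when [target] > cs5 (solubility = 9.40 mM, k = 12.0 h⁻¹)
    (constants at 25 °C)

Carried down from south-west with my activation energy, the result gives 0.508 % for north-west, and it gives 15.0 % for a repeat of north-west at 20 °C, which gave 15.2 %. In south-west at 20 h, catalyst intermediate A, the resting state, held 87.0 % of the catalyst. Left ten times as long, north-west reached 4.83 %, about ten times its amount, and east reached 40.2 %, about ten times its amount. South-west reached 91.2 %, its starting material down from 70.5 % to 7.24 %.

(The earlier runs and the new flask were computed on assumed constants, and the scatter is random.)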